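**Plan**

1. Numbering: ring A with its pyran is a 2H-chromene (O1, C2, C3, C4, C4a, C5–C8, C8a); ring B is the cyclohexadienone with C1 quaternary (methyl, prenyl), C3 at the methylene bridge and C5 bearing the isobutyryl group.
2. Retrosynthesis: the O5–Si bond of a silyl ether goes first, then the pyran bonds C4a–C4 and O1–C2 (arene C–H/OH plus 3-methylbut-2-enal), then the C6–CH2 bond of the bridge (ring A monomer plus a 2-methylene ring B unit), then the C1–prenyl bond of ring B, and last the two aryl–acyl bonds.
3. Forward: ring B comes from 2,4,6-trihydroxytoluene (acylation, chlorine block on its one free carbon, asymmetric dearomative prenylation, dechlorination); ring A comes from phloroglucinol (acylation, silylation of the oxygen para to the ketone); the two are joined through CH2, the pyran is closed last on the dimer, and desilylation ends the route.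
4. Enabling feature: in the bridged dimer C4a is the only unsubstituted ring carbon. It lies between the free hydroxyl on C8a (ortho to the C8 isobutyryl) and the silylated O5, so condensation and closure can only place O1 next to C8. Ring B has no free carbon (C1 quaternary, C3 and C5 substituted).
5. Stereochemistry: the single stereocentre, C1 of ring B (S), is set by a palladium/chiral diphosphine allylic dearomatisation; it bears no hydrogen and is not touched afterwards.

Key step: step 8

Assumption: the facial preference of the chiral diphosphine for this phenoxide is not known in advance, so whichever ligand enantiomer delivers 6 as drawn is used; the enolised tricarbonyl units are drawn as one tautomer throughout.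

**Route**

Step 1
Reactants: 1 2,4,6-trihydroxytoluene; 2 isobutyryl chloride
Product: 3 1-(2,4,6-trihydroxy-3-methylphenyl)-2-methylpropan-1-one
Conditions: AlCl3 (3.5 equiv), PhNO2–CH2Cl2, 0 °C to 50 °C; then aq HCl
Reagents that add atoms: none
Why: Friedel–Crafts C-acylation of the electron-rich triol at one of its two equivalent free positions should stop at the monoketone, because the chelated aryl ketone deactivates the ring.

Step 2
Reactants: 3
Product: 4 1-(3-chloro-2,4,6-trihydroxy-5-methylphenyl)-2-methylpropan-1-one
Conditions: SO2Cl2 (1.0 equiv), CH2Cl2–Et2O, 0 °C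
Reagents that add atoms: sulfuryl chloride, O=S(=O)(Cl)Cl
Why: Electrophilic aromatic chlorination can only take place at the single unsubstituted ring carbon, and the chlorine then acts as a removable blocking group that excludes aromatic C-prenylation at this position in step 3.

Step 3
Reactants: 4; 5 3-methylbut-2-en-1-yl acetate (prenyl acetate)
Product: 6 (4R)-2-chloro-3,5-dihydroxy-4-methyl-4-(3-methylbut-2-en-1-yl)-6-(2-methylpropanoyl)cyclohexa-2,5-dien-1-one
Conditions: 5 (1.1 equiv), Pd2(dba)3·CHCl3 (2.5 mol%), trans-N,N'-bis[2-(diphenylphosphino)benzoyl]cyclohexane-1,2-diamine (7.5 mol%, enantiomer chosen to give (4R)-6), Et3N (2.5 equiv), CH2Cl2, 0 °C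
Reagents that add atoms: none
Why: This is a Tsuji–Trost asymmetric allylic alkylation used as an allylic dearomatisation of a phenol, in which the phenoxide of 4 should attack the unsubstituted terminus of the π-prenyl complex of zerovalent palladium through its methyl-bearing ring carbon (the free position is blocked and the other ring carbons carry the deactivating ketone and halogen), while the chiral diphosphine pocket differentiates the enantiotopic faces of the planar phenoxide and so sets the quaternary centre in the arrangement that is (S) in 7.

Step 4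
Reactants: 6
Product: 7 (4S)-3,5-dihydroxy-4-methyl-4-(3-methylbut-2-en-1-yl)-2-(2-methylpropanoyl)cyclohexa-2,5-dien-1-one (ring B monomer)
Conditions: Zn dust (5 equiv), AcOH–THF, 20 °C
Reagents that add atoms: none
Why: Zinc reduction of the α-chloro-β-dicarbonyl unit (reductive dehalogenation through the zinc enolate) should remove the blocking chlorine without touching the trisubstituted alkene or the ketones, and the quaternary stereocentre carries no hydrogen and cannot epimerise.

Step 5
Reactants: 8 phloroglucinol; 2 isobutyryl chloride
Product: 9 2-methyl-1-(2,4,6-trihydroxyphenyl)propan-1-one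
Conditions: AlCl3 (4 equiv), PhNO2–CH2Cl2, 0 °C to 40 °C; then aq HCl
Reagents that add atoms: none
Why: Friedel–Crafts acylation of phloroglucinol is expected to stop after one acyl group because the hydrogen-bonded ketone deactivates the ring.

Step 6
Reactants: 9
Product: 10 1-[4-(tert-butyldimethylsilyloxy)-2,6-dihydroxyphenyl]-2-methylpropan-1-one
Conditions: TBSCl (1.05 equiv), imidazole (2.2 equiv), DMF, −20 °C to 0 °C
Reagents that add atoms: tert-butyldimethylsilyl chloride, CC(C)(C)[Si](C)(C)Cl
Why: Silylation should select the hydroxyl para to the ketone, which is the most acidic and least hindered of the three, while the two ortho hydroxyls are hydrogen-bonded to or crowded by the isobutyryl group.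

Step 7
Reactants: 7; 10
Product: 13 silyl-blocked bridged dimer (ring B of 7 joined from its C3 through CH2 to a free ring carbon of 10), via ring B Mannich base 11 (not isolated), via 2-methylene trione 12 (not isolated)
Conditions: [CH2=NMe2]I (1.05 equiv), NaOAc (1.1 equiv), MeCN, 0 °C; then 10 (3 equiv), 60 °C
Reagents that add atoms: N,N-dimethylmethyleneiminium iodide (Eschenmoser's salt), C=[N+](C)C.[I-]
Why: A Mannich reaction at the only C–H of the vinylogous acid 7 should be followed on warming by retro-Mannich (E1cB) loss of dimethylamine to the 2-methylene trione and by Michael (Friedel–Crafts-type) addition of the arene at one of its two equivalent free carbons, each lying between the silyloxy group and a hydroxyl, with the excess of 10 suppressing a second alkylation.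

Step 8
Reactants: 13; 14 3-methylbut-2-enal
Product: 16 O5-tert-butyldimethylsilyl ether of the target, via vinyl ortho-quinone methide 15 (not isolated)
Conditions: 14 (3 equiv), piperidine (0.3 equiv), AcOH (0.3 equiv), 4 Å MS, toluene, 80 °C
Reagents that add atoms: none
Why: Piperidinium acetate turns 14 into its iminium ion, which is attacked by the only unsubstituted ring carbon of 13 (future C4a, between the free hydroxyl and the silyloxy group), and loss of piperidine through that neighbouring hydroxyl should give vinyl ortho-quinone methide 15. A thermal disrotatory oxa-6π electrocyclisation of 15 then forms O1–C2, closes the six-membered pyran ring and restores the arene, so that C4a–C4 and O1–C2 are the two skeletal bonds made. The closest known reaction type is the amine-salt-mediated condensation of phenols and 1,3-diones with α,β-unsaturated aldehydes to 2H-chromenes (Knoevenagel-type condensation followed by oxa-6π ring closure). No stereocentre is formed, because C2 carries two methyl groups, and C1 of ring B has no hydrogen and stays (S). The selectivity needed is that O1 ends up ortho to the C8 isobutyryl group: the silyl ether on O5 cannot become the quinone methide carbonyl, so only the hydroxyl next to the ketone can close, and ring B offers no free carbon (C1 quaternary, C3 and C5 substituted). A secondary ammonium salt is preferred to a primary one because primary amines would condense with the 2-acyl-1,3-dione of ring B to enaminones.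

Step 9
Reactants: 16
Product: 17 the target, (4S)-2-{[5,7-dihydroxy-2,2-dimethyl-8-(2-methylpropanoyl)-2H-chromen-6-yl]methyl}-3,5-dihydroxy-4-methyl-4-(3-methylbut-2-en-1-yl)-6-(2-methylpropanoyl)cyclohexa-2,5-dien-1-one
Conditions: Bu4NF (1.2 equiv), AcOH (1.5 equiv), THF, 0 °C
Reagents that add atoms: none
Why: Fluoride should cleave the aryl silyl ether through Si–F bond formation while the acetic acid buffer keeps the medium from turning basic, so that the methylene bridge, the chromene, the acidic enols and the stereocentre are left as they are.

**Compound list**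

1 | 2,4,6-trihydroxytoluene | Cc1c(O)cc(O)cc1O | starting material
2 | isobutyryl chloride | CC(C)C(Cl)=O | starting material
3 | 1-(2,4,6-trihydroxy-3-methylphenyl)-2-methylpropan-1-one | CC(C)C(=O)c1c(O)cc(O)c(C)c1O | intermediate
4 | 1-(3-chloro-2,4,6-trihydroxy-5-methylphenyl)-2-methylpropan-1-one | CC(C)C(=O)c1c(O)c(C)c(O)c(Cl)c1O | intermediate
5 | 3-methylbut-2-en-1-yl acetate (prenyl acetate) | CC(=O)OCC=C(C)C | starting material
6 | (4R)-2-chloro-3,5-dihydroxy-4-methyl-4-(3-methylbut-2-en-1-yl)-6-(2-methylpropanoyl)cyclohexa-2,5-dien-1-one; same spatial arrangement as 7, the descriptor differs only because chlorine raises the rank of its ring arm | CC(C)=CC[C@@]1(C)C(O)=C(Cl)C(=O)C(C(=O)C(C)C)=C1O | intermediate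
7 | (4S)-3,5-dihydroxy-4-methyl-4-(3-methylbut-2-en-1-yl)-2-(2-methylpropanoyl)cyclohexa-2,5-dien-1-one (ring B monomer) | CC(C)=CC[C@@]1(C)C(O)=CC(=O)C(C(=O)C(C)C)=C1O | intermediate
8 | phloroglucinol | Oc1cc(O)cc(O)c1 | starting material
9 | 2-methyl-1-(2,4,6-trihydroxyphenyl)propan-1-one | CC(C)C(=O)c1c(O)cc(O)cc1O | intermediate
10 | 1-[4-(tert-butyldimethylsilyloxy)-2,6-dihydroxyphenyl]-2-methylpropan-1-one | CC(C)C(=O)c1c(O)cc(O[Si](C)(C)C(C)(C)C)cc1O | intermediate
11 | ring B Mannich base (not isolated): (4S)-2-[(dimethylamino)methyl]-3,5-dihydroxy-4-methyl-4-(3-methylbut-2-en-1-yl)-6-(2-methylpropanoyl)cyclohexa-2,5-dien-1-one | CC(C)=CC[C@@]1(C)C(O)=C(CN(C)C)C(=O)C(C(=O)C(C)C)=C1O | intermediate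
12 | 2-methylene trione (not isolated): 5-hydroxy-6-methyl-2-methylidene-6-(3-methylbut-2-en-1-yl)-4-(2-methylpropanoyl)cyclohex-4-ene-1,3-dione, quaternary carbon arranged as in 7 | CC(C)=CC[C@@]1(C)C(=O)C(=C)C(=O)C(C(=O)C(C)C)=C1O | intermediate
13 | silyl-blocked bridged dimer: (4S)-2-{[6-(tert-butyldimethylsilyloxy)-2,4-dihydroxy-3-(2-methylpropanoyl)phenyl]methyl}-3,5-dihydroxy-4-methyl-4-(3-methylbut-2-en-1-yl)-6-(2-methylpropanoyl)cyclohexa-2,5-dien-1-one | CC(C)=CC[C@@]1(C)C(O)=C(Cc2c(O[Si](C)(C)C(C)(C)C)cc(O)c(C(=O)C(C)C)c2O)C(=O)C(C(=O)C(C)C)=C1O | intermediate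
14 | 3-methylbut-2-enal | CC(C)=CC=O | starting material
15 | vinyl ortho-quinone methide (not isolated): ring A of 13 with the former free carbon carrying an exocyclic (Z)-3-methylbut-2-en-1-ylidene group and the neighbouring oxygen as a ketone; ring B unchanged | CC(C)=CC[C@@]1(C)C(O)=C(CC2=C(O[Si](C)(C)C(C)(C)C)/C(=C/C=C(C)C)C(=O)C(C(=O)C(C)C)=C2O)C(=O)C(C(=O)C(C)C)=C1O | intermediate
16 | O5-tert-butyldimethylsilyl ether of the target: (4S)-2-{[5-(tert-butyldimethylsilyloxy)-7-hydroxy-2,2-dimethyl-8-(2-methylpropanoyl)-2H-chromen-6-yl]methyl}-3,5-dihydroxy-4-methyl-4-(3-methylbut-2-en-1-yl)-6-(2-methylpropanoyl)cyclohexa-2,5-dien-1-one | CC(C)=CC[C@@]1(C)C(O)=C(Cc2c(O[Si](C)(C)C(C)(C)C)c3c(c(C(=O)C(C)C)c2O)OC(C)(C)C=C3)C(=O)C(C(=O)C(C)C)=C1O | intermediate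
17 | CNP0301804.1: (4S)-2-{[5,7-dihydroxy-2,2-dimethyl-8-(2-methylpropanoyl)-2H-chromen-6-yl]methyl}-3,5-dihydroxy-4-methyl-4-(3-methylbut-2-en-1-yl)-6-(2-methylpropanoyl)cyclohexa-2,5-dien-1-one | CC(C)=CC[C@@]1(C)C(O)=C(Cc2c(O)c3c(c(C(=O)C(C)C)c2O)OC(C)(C)C=C3)C(=O)C(C(=O)C(C)C)=C1O | target

**Step count and risks**

Total step count: 9. Longest linear sequence: 7 steps (steps 1, 2, 3, 4, 7, 8 and 9, from 2,4,6-trihydroxytoluene); the ring A branch (steps 5 and 6) joins at step 7.

The three steps most likely to fail:

Step 3. What may go wrong: weak discrimination of the two ring faces by the diphosphine, attack through the tertiary terminus of the prenyl unit, or competing alkylation at the chlorine-bearing carbon. Fallback (resolution in place of asymmetric catalysis): setting out from 4, alkylation with 1-bromo-3-methylbut-2-ene and NaOMe in MeOH at 0 °C should give the racemic chloro dienone F1. Zinc in acetic acid would then give the racemic ring B monomer F2. Preparative chromatography on a chiral stationary phase (amylose tris(3,5-dimethylphenylcarbamate), CO2–MeOH with formic acid) would separate this into 7 and the unwanted (4R)-enantiomer F3, which is set aside. The route is rejoined at 7.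

Step 7. What may go wrong: self-condensation of the 2-methylene trione, a second alkylation of the product at its remaining ring A carbon, or loss of the silyl group to the liberated amine. Fallback (polarity reversed, ring A as the electrophile and ring B as the nucleophile): setting out from 10, one equivalent of N,N-dimethylmethyleneiminium iodide with NaOAc in CH2Cl2 at −20 °C should give the ring A Mannich base F4. Heated with 7 in toluene at 80 °C, this should lose dimethylamine to the ring A ortho-quinone methide F5, which is captured by the single enolic C–H of 7 in a conjugate addition. The route is rejoined at 13.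

Step 8. What may go wrong: retro-Michael cleavage and scrambling of the methylene bridge under amine and heat, enaminone formation on ring B, or slow condensation at the crowded carbon between the silyloxy group and the hydroxyl. Fallback (pyran closed before the bridge is made): setting out from 10, the same amine-salt condensation with 14 should give, through the monomer vinyl ortho-quinone methide F6, the monomer silyl chromene F7. Ring B monomer 7 is then taken as in step 7 through 11 to 12, and 12 is captured by the one remaining ring carbon of the chromene (its C6). The route is rejoined at 16.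

**Further compounds**

F1 | step 3 | racemic 2-chloro-3,5-dihydroxy-4-methyl-4-(3-methylbut-2-en-1-yl)-6-(2-methylpropanoyl)cyclohexa-2,5-dien-1-one | CC(C)=CCC1(C)C(O)=C(Cl)C(=O)C(C(=O)C(C)C)=C1O
F2 | step 3 | racemic 3,5-dihydroxy-4-methyl-4-(3-methylbut-2-en-1-yl)-2-(2-methylpropanoyl)cyclohexa-2,5-dien-1-one | CC(C)=CCC1(C)C(O)=CC(=O)C(C(=O)C(C)C)=C1O
F3 | step 3 | (4R)-3,5-dihydroxy-4-methyl-4-(3-methylbut-2-en-1-yl)-2-(2-methylpropanoyl)cyclohexa-2,5-dien-1-one (enantiomer of 7) | CC(C)=CC[C@]1(C)C(O)=CC(=O)C(C(=O)C(C)C)=C1O
F4 | step 7 | 1-[4-(tert-butyldimethylsilyloxy)-3-[(dimethylamino)methyl]-2,6-dihydroxyphenyl]-2-methylpropan-1-one (ring A Mannich base) | CC(C)C(=O)c1c(O)cc(O[Si](C)(C)C(C)(C)C)c(CN(C)C)c1O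
F5 | step 7 | ring A ortho-quinone methide: 5-(tert-butyldimethylsilyloxy)-3-hydroxy-6-methylidene-2-(2-methylpropanoyl)cyclohexa-2,4-dien-1-one | C=C1C(O[Si](C)(C)C(C)(C)C)=CC(O)=C(C(=O)C(C)C)C1=O
F6 | step 8 | monomer vinyl ortho-quinone methide: (Z)-5-(tert-butyldimethylsilyloxy)-3-hydroxy-6-(3-methylbut-2-en-1-ylidene)-2-(2-methylpropanoyl)cyclohexa-2,4-dien-1-one | CC(C)C(=O)C1=C(O)C=C(O[Si](C)(C)C(C)(C)C)/C(=C/C=C(C)C)C1=O
F7 | step 8 | 1-[5-(tert-butyldimethylsilyloxy)-7-hydroxy-2,2-dimethyl-2H-chromen-8-yl]-2-methylpropan-1-one (monomer silyl chromene) | CC(C)C(=O)c1c(O)cc(O[Si](C)(C)C(C)(C)C)c2C=CC(C)(C)Oc12
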